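A run stopped at its time leaves a leftover: starting material that has passed the first step but still waits as intermediate A or intermediate B. That leftover is what to watch on repeating these flasks.

in all of them: starting material 17 mM; protic impurity 3.40 mM; time 4.0 min
- theta: temperature 65 °C
- gamma: temperature 35 °C
- epsilon: at 65 °C until 50 s, from then on at 35 °C

- the best flask by amount of product, in percent of the starting material charged; "all alike" if 1.5 percentage points covers them all (theta / gamma / epsilon / all alike)
- amount of product at the end, in percent of the starting material charged, theta
- amount of product at the end, in percent of the starting material charged, gamma
- amount of product at the end, in percent of the starting material charged, epsilon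

- a species is counted by the starting material in it: one idle adduct counts as two
- amounts and yields of product count idle adduct too
- all constants are for 35 °C and move with temperature by the activation energies and enthalpies
- in an amount of product, one idle adduct counts as one product

    starting material → intermediate A (k1 = 0.92 /min, Ea1 = 87.0 kJ/mol)
    intermediate A → product (k2 = 0.097 /min, Ea2 = 94.0 kJ/mol)
    intermediate A ⇌ intermediate B (K3 = 0.40, k3 = 0.32 /min, Ea3 = 95.0 kJ/mol, ΔH3 = −19.0 kJ/mol)
    starting material + protic impurity → quenched substrate (k4 = 180 /M/min, Ea4 = 53.0 kJ/mol)
    starting material + product ⇌ idle adduct, settled at all times (K5 = 36 /M, ΔH5 = −4.00 kJ/mol)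
    starting material ⇌ dormant form (K6 = 18, k6 = 0.021 /min, Ea6 = 92.0 kJ/mol, ΔH6 = −34.0 kJ/mol)
    (constants at 35 °C)

Our own reckoning follows the rate of product formation, not the concentrations. Starting material goes to intermediate A with constant k_a, and intermediate A goes to product with constant k_p, which is 0.097 /min at 35 °C. Intermediate A also exchanges with intermediate B, with a balance K (B over A) of 0.40 and a relaxation half-life of 0.619 min in gamma. We take this exchange as in balance, so the pool of A and B holds the free share 1/(1+K) as intermediate A. The drain constant k_d, the free share times k_p, is the rate constant at which the whole pool turns to product: 0.0693 /min at 35 °C. This gives the pool a half-life of 10.0 min, longer than the exchange needs, which justifies the balance. At 65 °C, k_p rises to 2.51 /min and K falls to 0.207, so k_d becomes 2.08 /min.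

Two more things hold the rate back. The pool must first fill, and we count that as a delay of 1/k_a: 1.09 min at 35 °C and 0.0534 min at 65 °C. The quench also takes starting material, with constant k_q. The ratio s = k_a/k_q is a concentration, the level of protic impurity at which the two rates match: 5.11 mM at 35 °C and 16.6 mM at 65 °C. Divided by the protic impurity present, it gives the selectivity factor between the two ways, 1.5 just after the start of gamma. The protic impurity falls e-fold for each s of starting material that passes to intermediate A, not for each s used; as a rough step we let the whole charge pass, which overstates the quench somewhat. With charges c and H, the share reaching the pool is F = 1 − (H/c)(1 − exp(−c/s)): 80.7 % cold and 87.2 % hot. We drop the dormant form, since k_a is the faster way out.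

Product is then F times the drained part of the pool. We reckon 87.2 % for theta and 14.8 % for gamma. Epsilon drains at the hot constant until 50 s and at the cold one afterwards, which gives 73.4 %. Our best flask is theta.

The forecast names theta, with 86.5 % for theta, 16.5 % for gamma and 72.5 % for epsilon, figures that differ from ours in each flask. Its ground at the hot end is that “the first-order step outruns the low-barrier quench”.

The simulation gives theta as best, with 86.5 % for theta, 16.3 % for gamma and 72.5 % for epsilon.

Gamma falls short for want of time: it holds 16.3 % at 4.0 min and 74.1 % at 40.0 min. Its pool half-life of 10.0 min exceeds the 4.0 min given, so the 44.2 % of intermediate A and 17.5 % of intermediate B at the end of gamma are still on their way to product. Read at 10 min, the same flask should hold 37.2 % by the drain constant, and the run gives 37.4 %.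

The constants belong to no real substance.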